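## Structural features

The target is a depside: ring A, a fully substituted benzoyl unit, is joined through its carboxyl carbon to the oxygen on C4 of ring B, the methyl orsellinate unit (CO2Me at C1, OH at C2, CH3 at C6, C3 and C5 unsubstituted). Around ring A the substituents are the depside carbonyl at C1, CH3 at C2, Cl at C3, OH at C4, CH3 at C5 and OH at C6. There is no stereocentre and no hindered axis, so every selectivity question is regiochemical or chemoselective. The fragile points are the inter-ring aryl ester (an aryloxide leaving group, open to alkoxides, amines and unbuffered fluoride), the methyl ester, three oxidizable phenols and the aryl chloride, which would not survive hydrogenolysis. The real difficulty is twofold: the depside carbonyl lies between C2–CH3 and C6–OH, so making this ester by acylating a phenol with a ring A acid is slow and needs a protected acid, and six contiguous, different substituents on ring A are awkward to set by successive aromatic substitutions. The key step exploits the fact that ring A C3–C4–C5–C6 (oxygen on C4 and C6, methyl on C5) is the chain C4–C3–C2–C1 of an enolized 2-methylcyclohexane-1,3-dione, while C1 with its carboxyl and C2 with its methyl are the two sp carbons of a but-2-ynoate, which can be hung on ring B O4 as an unhindered ester before ring A exists. A second useful feature is that ring A, with two hydroxyls directing to C3, is far more electron-rich than ring B, so the chlorine can be introduced last.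

## Logic of the disconnections

11 to 10: the ring A C3–Cl bond is cut. C3 is the only unsubstituted carbon of ring A and is ortho to the C4 hydroxyl and para to the C6 hydroxyl, so an electrophilic chlorine source should go there. Removing the halogen keeps it out of the thermal step and avoids a chlorinated diene, which is not accessible from 1 because halogenation of 1 goes to its doubly activated C2. The forward step must discriminate ring A (two free hydroxyls) from ring B (one chelated hydroxyl, one acyloxy group, one ester) and stop after one substitution.

10 to 9: the three O–Si bonds are cut (functional-group interconversion). All three phenols are masked as silyl ethers so that nothing acidic is present during the cycloaddition and one buffered fluoride treatment releases them together. The forward step must leave the inter-ring aryl ester and the methyl ester untouched.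

9 to 3 and 7 (through 8): ring A is cut at C1–C6 and C2–C3 after formally re-inserting a two-carbon bridge across C3 and C6. This turns the hexasubstituted arene into a seven-carbon cyclic diene and an alkynoate, and the hindered benzoate ester is already present in 7 as an ester of an unhindered acid. The forward step needs the unsubstituted diene terminus to bond to the methyl-bearing alkyne carbon, needs both partners to tolerate prolonged heating, and needs an aprotic alkyne partner. For that reason the ring B C2 oxygen is a silyl ether and not an acetal: it is installed with a non-nucleophilic base, avoids a carcinogenic chloromethyl ether, and leaves with the other silyl groups.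

7 to 6: the O–Si bond on ring B O2 is cut. The demand is a silylation that neither adds a nucleophile to the ynoate nor cleaves the aryl ester.

6 to 4 and 5: the acyl C–O bond between the but-2-ynoyl carbonyl and ring B O4 is cut. Both pieces are commercial, the acid is unhindered, and the 4-hydroxyl of 4 is free while the 2-hydroxyl is tied up in a hydrogen bond to the ester. The forward step must acylate once, at O4, without conjugate addition of the acyl-transfer catalyst to the triple bond.

3 to 1 (through 2): the two O–Si bonds are cut, giving the symmetrical dione. Because 3 is symmetrical about its methyl-bearing carbon, deprotonation of 2 on either side leads to the same diene, so only anhydrous handling is demanded.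

## Other disconnections considered

Alternative 1: The cut is the ring A C1–C2 bond, which opens ring A to the open-chain aryl ester A2 (methyl 2-hydroxy-6-methyl-4-[(4-methyl-3,5,7-trioxooctanoyl)oxy]benzoate).
- Forward key step: mild base then acid would add the chain C2 methylene to the C7 ketone, dehydrate and enolize to give A1, which is identical with 10. A2 would be reached from 4 by trapping the acylketene released on heating the dioxinone A3 (2,2-dimethyl-6-(3,5-dioxohexan-2-yl)-4H-1,3-dioxin-4-one).
- In favour: like the chosen plan, it places the inter-ring ester on an unhindered acyl donor before ring A exists, so the two are equal on that point. It is better on protecting groups, because A1 appears with all ring A hydroxyls free and the desilylation step disappears. The conditions are mild.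
- Against: A2 is an aryl ester of a triketo acid. Under the base needed for the aldol, the C5 enol oxygen can close onto C1, or C6 can attack C1 in a Claisen mode. Either path expels the ring B aryloxide and destroys the depside bond. A second aldol mode (C8 onto C3) is also open.
- Comparison: structurally both plans build ring A last and need the same late chlorination (equal). Mechanistically this is an ionic folding with several competing modes steered only by conditions, against a pericyclic step whose connectivity is set by orbital polarization. On step economy, A3 needs its own multi-step synthesis, which outweighs the saved deprotection.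

Alternative 2: The cut removes both bonds to the depside carbonyl carbon (ring A C1–C and C–O).
- Forward key step: the iodide A5 (1-chloro-3-iodo-4,6-bis(methoxymethoxy)-2,5-dimethylbenzene), carbon monoxide A6 and 4 would be joined with Pd(OAc)2, Xantphos and triethylamine. The sequence is oxidative addition of the C–I bond to zerovalent palladium, insertion of A6, and transfer of the acyl group to the 4-oxygen of 4, giving A4.
- In favour: it is the most convergent plan and builds no ring. It is better than the chosen plan on halogen placement, since the chlorine is already fixed in A5 and no late site selection arises. Its step count should be equal or lower.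
- Against: the acylpalladium species is flanked by CH3 and an acetal oxygen and must be captured by a weak, bulky aryloxide, so the hindered acylation returns in organometallic form. Reduction of the C–I bond and direct C–O coupling compete, and 4 offers two hydroxyls. A toxic gas is needed, A5 needs a carcinogenic chloromethyl ether reagent, and unmasking A4 needs protic acid in the presence of the depside ester.
- Comparison: the chosen plan is longer by about one step but replaces a three-component catalytic cycle with a hindered acyl transfer by a thermal reaction with one competent dienophile.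

Alternative 3: The cut is at ring B C2–C3 and C1–C6.
- Forward key step: the pyranone ester A8 (6-methyl-2-oxo-2H-pyran-4-yl 3-chloro-4,6-bis(methoxymethoxy)-2,5-dimethylbenzoate) and the alkyne A9 (methyl 3-methoxyprop-2-ynoate) would be heated. Cycloaddition across pyranone C3 and C6 followed by decarboxylative aromatization gives A7.
- In favour: it belongs to the same mechanistic family as the chosen key step (cycloaddition, then irreversible loss of a small bridge), so the two are equal in the certainty of the aromatization. It is better in that the chlorine is in place beforehand.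
- Against: it constructs the ring that can be bought as 4 and leaves the difficult ring A to be made elsewhere. A8 must be made by acylating a weakly nucleophilic pyranone hydroxyl with a hindered ring A acyl chloride, so the hindered esterification returns. A8 is an enol ester liable to acyl transfer on heating. The pyranone is an electron-poor, sluggish diene and A9 a push–pull alkyne, so high temperatures are expected. A7 carries a methyl ether on ring B O2 that needs a Lewis acid for removal next to the depside ester.
- Comparison: on structure and step economy the chosen plan is clearly ahead. On mechanism the two are comparable.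

Key step: step 4

Remark on the chemistry: ring A is numbered from the carbon bearing the depside carbonyl (C1) through C2 (CH3), C3 (Cl), C4 (OH), C5 (CH3) to C6 (OH). Systematic benzoyl locants in the chlorine-free compounds run the other way. Diene carbons C1, C2, C3 and C4 of 3 become ring A C6, C5, C4 and C3. Adduct 8 is chiral and forms as a racemate, and its two bridgehead stereocentres vanish on aromatization.

## Steps

Step 1
Reactants: 1 2-methylcyclohexane-1,3-dione
Product: 3 2-methyl-1,3-bis(trimethylsilyloxy)cyclohexa-1,3-diene, via monosilyl enol ether 2 (not isolated)
Conditions: HN(SiMe3)2 (0.6 equiv), imidazole (2 mol %), toluene, 110 °C, then evaporate; LiN(iPr)2 (1.1 equiv), THF, −78 °C; Me3SiCl (1.3 equiv), −78 °C → rt; pentane, filter, distil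
Reagents that add atoms: hexamethyldisilazane C[Si](C)(C)N[Si](C)(C)C; chlorotrimethylsilane C[Si](C)(C)Cl
Why: O-silylation of the enolized dione gives the vinylogous silyl ester 2, and kinetic deprotonation with the amide base followed by O-silylation of the dienolate (silyl enol ether formation) should give 3; since 3 is symmetrical about C2, removal of a proton from either CH2 next to the oxygenated carbons leads to the same diene.

Step 2
Reactants: 4 methyl 2,4-dihydroxy-6-methylbenzoate (methyl orsellinate); 5 but-2-ynoic acid
Product: 6 methyl 4-(but-2-ynoyloxy)-2-hydroxy-6-methylbenzoate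
Conditions: DCC (1.1 equiv), 4-(dimethylamino)pyridine (5 mol %), CH2Cl2, −20 → 0 °C
Reagents that add atoms: none
Why: Steglich esterification; the 4-hydroxyl is free and the more acidic one, whereas the 2-hydroxyl is locked in a hydrogen bond to the ester carbonyl, so one equivalent of activated acid should go to O4, and the low temperature with little catalyst limits amine addition to the ynoate.

Step 3
Reactants: 6 methyl 4-(but-2-ynoyloxy)-2-hydroxy-6-methylbenzoate
Product: 7 methyl 4-(but-2-ynoyloxy)-2-[(tert-butyldimethylsilyl)oxy]-6-methylbenzoate
Conditions: t-BuMe2SiOTf (1.2 equiv), 2,6-lutidine (1.5 equiv), CH2Cl2, 0 °C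
Reagents that add atoms: tert-butyldimethylsilyl trifluoromethanesulfonate CC(C)(C)[Si](C)(C)OS(=O)(=O)C(F)(F)F
Why: Silylation of a chelated phenol with a silyl triflate and a hindered pyridine base; the base cannot add to the ynoate or cleave the aryl ester, and the silyl ether removes the only acidic proton that could protodesilylate 3 in step 4.

Step 4
Reactants: 3 2-methyl-1,3-bis(trimethylsilyloxy)cyclohexa-1,3-diene; 7 methyl 4-(but-2-ynoyloxy)-2-[(tert-butyldimethylsilyl)oxy]-6-methylbenzoate
Product: 9 methyl 2-[(tert-butyldimethylsilyl)oxy]-4-{[3,6-dimethyl-2,4-bis(trimethylsilyloxy)benzoyl]oxy}-6-methylbenzoate, via bicyclooctadiene adduct 8 (not isolated)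
Conditions: 3 (2.0 equiv), mesitylene, 150 °C, argon (open to a bubbler), 24 h; then volatiles off under high vacuum
Reagents that add atoms: none
Why: This is an Alder–Rickert reaction, the closest known type being the synthesis of resorcylates from 1,3-bis(silyloxy)cyclohexa-1,3-dienes and alk-2-ynoates. A normal-electron-demand, asynchronous [4+2] cycloaddition between the electron-rich diene of 3 and the electron-poor triple bond of 7 should give the bicyclo[2.2.2]octa-2,5-diene 8, in which diene C4 has bonded to the methyl-bearing alkyne carbon (ring A C2–C3) and diene C1 to the carboxyl-bearing alkyne carbon (ring A C1–C6). At the reaction temperature 8 should undergo a retro-[4+2] cycloreversion that expels its saturated two-carbon bridge as ethylene, which is irreversible because the gas escapes and ring A becomes aromatic. Ring A is therefore closed by an intermolecular cycloaddition that makes two sigma bonds at once, not by cyclization of a tethered chain, and is aromatized by the cycloreversion. No stereocentre is created in 9; the two bridgehead centres of 8 are fixed relative to each other by the bicycle, arise as a racemate and disappear with the ethylene. The selectivity needed is regiochemical: both silyloxy groups push electron density to the unsubstituted terminus C4, and the aryl ester makes the methyl-bearing beta carbon of the alkyne the electrophilic end, so the two polarizations reinforce each other. Chemoselectivity should follow from the triple bond being the only competent dienophile in 7, with the silyl ether on ring B keeping the medium aprotic. Excess 3 covers its slow thermal isomerization, and 9 is used without chromatography because aryl trimethylsilyl ethers hydrolyse on silica.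

Step 5
Reactants: 9 methyl 2-[(tert-butyldimethylsilyl)oxy]-4-{[3,6-dimethyl-2,4-bis(trimethylsilyloxy)benzoyl]oxy}-6-methylbenzoate
Product: 10 methyl 4-[(2,4-dihydroxy-3,6-dimethylbenzoyl)oxy]-2-hydroxy-6-methylbenzoate
Conditions: Bu4NF (3.3 equiv), AcOH (3.6 equiv), THF, 0 °C → rt
Reagents that add atoms: none
Why: Fluoride-induced cleavage of aryl silyl ethers, driven by the strength of the Si–F bond; the acetic acid buffer protonates each aryloxide as it forms, so the inter-ring aryl ester, whose carbonyl is also shielded by two ortho substituents, and the methyl ester should not be attacked.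

Step 6
Reactants: 10 methyl 4-[(2,4-dihydroxy-3,6-dimethylbenzoyl)oxy]-2-hydroxy-6-methylbenzoate
Product: 11 methyl 4-[(3-chloro-4,6-dihydroxy-2,5-dimethylbenzoyl)oxy]-2-hydroxy-6-methylbenzoate
Conditions: SO2Cl2 (1.0 equiv, slow addition), Et2O, 0 °C
Reagents that add atoms: sulfuryl chloride ClS(Cl)(=O)=O
Why: Electrophilic aromatic chlorination; ring A C3 is the only unsubstituted carbon of ring A and is ortho to the C4 hydroxyl and para to the C6 hydroxyl, whereas ring B has a single chelated hydroxyl, an acyloxy group and an ester and should react much more slowly, and one equivalent at low temperature limits further chlorination.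

## Compound list

1 | 2-methylcyclohexane-1,3-dione | CC1C(=O)CCCC1=O | starting material
2 | 2-methyl-3-(trimethylsilyloxy)cyclohex-2-en-1-one | CC1=C(O[Si](C)(C)C)CCCC1=O | intermediate
3 | 2-methyl-1,3-bis(trimethylsilyloxy)cyclohexa-1,3-diene | C[Si](C)(C)OC1=C(C)C(O[Si](C)(C)C)=CCC1 | intermediate
4 | methyl 2,4-dihydroxy-6-methylbenzoate (methyl orsellinate) | COC(=O)c1c(C)cc(O)cc1O | starting material
5 | but-2-ynoic acid | CC#CC(O)=O | starting material
6 | methyl 4-(but-2-ynoyloxy)-2-hydroxy-6-methylbenzoate | COC(=O)c1c(C)cc(OC(=O)C#CC)cc1O | intermediate
7 | methyl 4-(but-2-ynoyloxy)-2-[(tert-butyldimethylsilyl)oxy]-6-methylbenzoate | COC(=O)c1c(C)cc(OC(=O)C#CC)cc1O[Si](C)(C)C(C)(C)C | intermediate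
8 | 3-[(tert-butyldimethylsilyl)oxy]-4-(methoxycarbonyl)-5-methylphenyl 3,6-dimethyl-1,5-bis(trimethylsilyloxy)bicyclo[2.2.2]octa-2,5-diene-2-carboxylate (racemate, transient) | COC(=O)c1c(C)cc(OC(=O)C2=C(C)C3CCC2(O[Si](C)(C)C)C(C)=C3O[Si](C)(C)C)cc1O[Si](C)(C)C(C)(C)C | intermediate
9 | methyl 2-[(tert-butyldimethylsilyl)oxy]-4-{[3,6-dimethyl-2,4-bis(trimethylsilyloxy)benzoyl]oxy}-6-methylbenzoate | COC(=O)c1c(C)cc(OC(=O)c2c(C)cc(O[Si](C)(C)C)c(C)c2O[Si](C)(C)C)cc1O[Si](C)(C)C(C)(C)C | intermediate
10 | methyl 4-[(2,4-dihydroxy-3,6-dimethylbenzoyl)oxy]-2-hydroxy-6-methylbenzoate | COC(=O)c1c(C)cc(OC(=O)c2c(C)cc(O)c(C)c2O)cc1O | intermediate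
11 | methyl 4-[(3-chloro-4,6-dihydroxy-2,5-dimethylbenzoyl)oxy]-2-hydroxy-6-methylbenzoate | COC(=O)c1c(C)cc(OC(=O)c2c(C)c(Cl)c(O)c(C)c2O)cc1O | target

## Step count and least certain steps

Total step count: 6. Longest linear sequence: 5 steps (4 → 6 → 7 → 9 → 10 → 11). The diene branch (1 → 3) is one step and joins at step 4.

Step 4 (key step). The cycloaddition onto a beta-methyl-substituted alkynoate is slow. Thermal 1,5-hydrogen shift in the diene (which moves it out of the 1,3-dioxygenated arrangement) and adventitious protodesilylation may therefore consume 3 before 7 is converted. Any higher temperature then needed may erode regiocontrol. The fallback forms the depside ester by acylation with a preformed ring A acid; it sets out from 4 and returns at 10. Commercial 2,5-dimethylresorcinol (Cc1cc(O)c(C)c(O)c1) would be formylated at one of its two equivalent open positions (Vilsmeier–Haack, POCl3, DMF) to 2,4-dihydroxy-3,6-dimethylbenzaldehyde F1. Both hydroxyls would be benzylated (BnBr, K2CO3, DMF, 60 °C) to give 2,4-bis(benzyloxy)-3,6-dimethylbenzaldehyde F2. Pinnick oxidation (NaClO2, NaH2PO4, 2-methylbut-2-ene, t-BuOH–H2O) would give 2,4-bis(benzyloxy)-3,6-dimethylbenzoic acid F3. F3 and 4 would be condensed with trifluoroacetic anhydride in toluene at rt, where the mixed anhydride should acylate the free 4-hydroxyl of 4 and not the chelated 2-hydroxyl, to give methyl 4-{[2,4-bis(benzyloxy)-3,6-dimethylbenzoyl]oxy}-2-hydroxy-6-methylbenzoate F4. Hydrogenolysis (H2, Pd/C, EtOAc) should then give 10, which continues with step 6. The price is the slow hindered acylation that the main route avoids, and more operations.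

Step 6. Site selectivity may be lost: chlorination may spill into ring B (C3 or C5), or continue on ring A by ipso attack at the methyl-bearing C5 between the two hydroxyls with dearomatization, since the free phenol of ring B is also an activated arene. The fallback chlorinates before the ring B phenol is unveiled; it sets out from 9 and returns at 11. Brief acid-catalysed methanolysis of 9 (citric acid, MeOH–THF, 0 °C) should remove only the two trimethylsilyl groups and give methyl 2-[(tert-butyldimethylsilyl)oxy]-4-[(2,4-dihydroxy-3,6-dimethylbenzoyl)oxy]-6-methylbenzoate F5. Chlorination (N-chlorosuccinimide, MeCN, 0 °C → rt) then meets a ring B whose only donor is a bulky, weakly donating silyloxy group and should give methyl 2-[(tert-butyldimethylsilyl)oxy]-4-[(3-chloro-4,6-dihydroxy-2,5-dimethylbenzoyl)oxy]-6-methylbenzoate F6. Bu4NF with AcOH in THF would release 11.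

Step 1. The second silylation may be incomplete, or the moisture-sensitive diene may hydrolyse in part during isolation. The charge of 3 would then contain 2 or 1, whose acidic enol strips silyl groups from more diene in step 4. The fallback uses soft enolization to a more robust diene; it sets out from 1 and returns at 10. Treating 1 with t-BuMe2SiOTf (2.3 equiv) and Et3N in CH2Cl2 (0 °C → rt) should give 2-methyl-1,3-bis[(tert-butyldimethylsilyl)oxy]cyclohexa-1,3-diene F7 without any amide base; it should tolerate a quick bicarbonate work-up and storage. Heating F7 with 7 as in step 4 should give methyl 4-({2,4-bis[(tert-butyldimethylsilyl)oxy]-3,6-dimethylbenzoyl}oxy)-2-[(tert-butyldimethylsilyl)oxy]-6-methylbenzoate F8, which can be chromatographed. Bu4NF with AcOH in THF should convert F8 into 10.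

Step 5. If the medium turns basic, the released aryloxides or fluoride may cleave or transfer the inter-ring aryl ester, since the ring B aryloxide is a good leaving group. The fallback is a protecting-group scheme that needs no fluoride; it sets out from 6 and returns at 10. 6 would be silylated with N,O-bis(trimethylsilyl)acetamide (CH2Cl2, rt, volatiles removed) to give methyl 4-(but-2-ynoyloxy)-6-methyl-2-(trimethylsilyloxy)benzoate F9. Heating F9 with 3 as in step 4 should give methyl 4-{[3,6-dimethyl-2,4-bis(trimethylsilyloxy)benzoyl]oxy}-6-methyl-2-(trimethylsilyloxy)benzoate F10. All three silyl ethers would then be removed by acid-catalysed methanolysis (citric acid, MeOH–THF, rt) to give 10, with no base or fluoride at any point.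

## Further compounds

F1 | step 4 | 2,4-dihydroxy-3,6-dimethylbenzaldehyde | Cc1cc(O)c(C)c(O)c1C=O
F2 | step 4 | 2,4-bis(benzyloxy)-3,6-dimethylbenzaldehyde | Cc1cc(OCc2ccccc2)c(C)c(OCc2ccccc2)c1C=O
F3 | step 4 | 2,4-bis(benzyloxy)-3,6-dimethylbenzoic acid | Cc1cc(OCc2ccccc2)c(C)c(OCc2ccccc2)c1C(=O)O
F4 | step 4 | methyl 4-{[2,4-bis(benzyloxy)-3,6-dimethylbenzoyl]oxy}-2-hydroxy-6-methylbenzoate | COC(=O)c1c(C)cc(OC(=O)c2c(C)cc(OCc3ccccc3)c(C)c2OCc4ccccc4)cc1O
F5 | step 6 | methyl 2-[(tert-butyldimethylsilyl)oxy]-4-[(2,4-dihydroxy-3,6-dimethylbenzoyl)oxy]-6-methylbenzoate | COC(=O)c1c(C)cc(OC(=O)c2c(C)cc(O)c(C)c2O)cc1O[Si](C)(C)C(C)(C)C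
F6 | step 6 | methyl 2-[(tert-butyldimethylsilyl)oxy]-4-[(3-chloro-4,6-dihydroxy-2,5-dimethylbenzoyl)oxy]-6-methylbenzoate | COC(=O)c1c(C)cc(OC(=O)c2c(C)c(Cl)c(O)c(C)c2O)cc1O[Si](C)(C)C(C)(C)C
F7 | step 1 | 2-methyl-1,3-bis[(tert-butyldimethylsilyl)oxy]cyclohexa-1,3-diene | CC(C)(C)[Si](C)(C)OC1=C(C)C(O[Si](C)(C)C(C)(C)C)=CCC1
F8 | step 1 | methyl 4-({2,4-bis[(tert-butyldimethylsilyl)oxy]-3,6-dimethylbenzoyl}oxy)-2-[(tert-butyldimethylsilyl)oxy]-6-methylbenzoate | COC(=O)c1c(C)cc(OC(=O)c2c(C)cc(O[Si](C)(C)C(C)(C)C)c(C)c2O[Si](C)(C)C(C)(C)C)cc1O[Si](C)(C)C(C)(C)C
F9 | step 5 | methyl 4-(but-2-ynoyloxy)-6-methyl-2-(trimethylsilyloxy)benzoate | COC(=O)c1c(C)cc(OC(=O)C#CC)cc1O[Si](C)(C)C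
F10 | step 5 | methyl 4-{[3,6-dimethyl-2,4-bis(trimethylsilyloxy)benzoyl]oxy}-6-methyl-2-(trimethylsilyloxy)benzoate | COC(=O)c1c(C)cc(OC(=O)c2c(C)cc(O[Si](C)(C)C)c(C)c2O[Si](C)(C)C)cc1O[Si](C)(C)C
A1 | alternative 1 | methyl 4-[(2,4-dihydroxy-3,6-dimethylbenzoyl)oxy]-2-hydroxy-6-methylbenzoate (identical with 10) | COC(=O)c1c(C)cc(OC(=O)c2c(C)cc(O)c(C)c2O)cc1O
A2 | alternative 1 | methyl 2-hydroxy-6-methyl-4-[(4-methyl-3,5,7-trioxooctanoyl)oxy]benzoate (racemic, enolizable) | COC(=O)c1c(C)cc(OC(=O)CC(=O)C(C)C(=O)CC(C)=O)cc1O
A3 | alternative 1 | 2,2-dimethyl-6-(3,5-dioxohexan-2-yl)-4H-1,3-dioxin-4-one (racemic, enolizable) | CC(=O)CC(=O)C(C)C1=CC(=O)OC(C)(C)O1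
A4 | alternative 2 | methyl 4-{[3-chloro-4,6-bis(methoxymethoxy)-2,5-dimethylbenzoyl]oxy}-2-hydroxy-6-methylbenzoate | COC(=O)c1c(C)cc(OC(=O)c2c(C)c(Cl)c(OCOC)c(C)c2OCOC)cc1O
A5 | alternative 2 | 1-chloro-3-iodo-4,6-bis(methoxymethoxy)-2,5-dimethylbenzene | COCOc1c(C)c(OCOC)c(Cl)c(C)c1I
A6 | alternative 2 | carbon monoxide | [C-]#[O+]
A7 | alternative 3 | methyl 4-{[3-chloro-4,6-bis(methoxymethoxy)-2,5-dimethylbenzoyl]oxy}-2-methoxy-6-methylbenzoate | COC(=O)c1c(C)cc(OC(=O)c2c(C)c(Cl)c(OCOC)c(C)c2OCOC)cc1OC
A8 | alternative 3 | 6-methyl-2-oxo-2H-pyran-4-yl 3-chloro-4,6-bis(methoxymethoxy)-2,5-dimethylbenzoate | Cc1cc(OC(=O)c2c(C)c(Cl)c(OCOC)c(C)c2OCOC)cc(=O)o1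
A9 | alternative 3 | methyl 3-methoxyprop-2-ynoate | COC#CC(=O)OC
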